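**Retrosynthetic overview**
1. The target is a (1R,3S,6R,4Z)-germacranolide: ring A (butenolide) fused to ring B (ten-membered carbocycle). The free C1–OH is told apart from the two acetates by a temporary C1 chloroacetate, and C1 is set by CBS reduction of the macrocyclic 1-ketone.
2. Ring B is closed last, at C1–C10, by an intramolecular Nozaki–Hiyama–Kishi reaction of a 2-iodoalkene with the C1 aldehyde.
3. Ring A is formed before that by lactonisation of a (Z)-γ-hydroxy tetrasubstituted enoate, built by syn-carbocupration of a C6 γ-silyloxy ynoate (brings C8–C10/C14) and trapping with ICH2Bpin (brings C13).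
4. The C6 carbinol and its ynoate come from a Zn–ProPhenol alkynylation of a Z-enal with methyl propiolate; the Z-C4=C5 alkene comes from Me2CuLi syn-addition to a C3 ynoate.
5. C3 is the first stereocentre, set by ketoreductase reduction of an achiral ynone. Order of ring formation: ring A, then ring B.

Locants are germacranolide locants (C1 carbinol, C3 acetoxy carbon, C4=C5, C6 lactone CH, C7=C11, C12 carbonyl, C13 CH2O, C10=C14, C15 methyl). PMB = 4-methoxybenzyl, TBS = tert-butyldimethylsilyl, TES = triethylsilyl, TMS = trimethylsilyl, Bpin = 4,4,5,5-tetramethyl-1,3,2-dioxaborolan-2-yl.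

Assumption: in step 11 the (S,S)-ProPhenol–zinc catalyst is taken to direct Si-face alkynylation of the enal (giving 6R); if the sense proves to be the reverse, the (R,R)-ligand is used with no other change.

**Route**

Step 1
Reactants: 1 3-[(4-methoxybenzyl)oxy]propan-1-ol
Product: 2 3-[(4-methoxybenzyl)oxy]propanal
Conditions: TEMPO (10 mol%), PhI(OAc)2, CH2Cl2, rt
Reagents that add atoms: none
Why: Nitroxyl-catalysed oxidation (TEMPO/PhI(OAc)2) of a primary alcohol stops at the aldehyde under near-neutral conditions that do not cause β-elimination of the PMB ether.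

Step 2
Reactants: 2 3-[(4-methoxybenzyl)oxy]propanal; 3 ethynyltrimethylsilane
Product: 5 rac-5-[(4-methoxybenzyl)oxy]-1-(trimethylsilyl)pent-1-yn-3-ol, via lithium (trimethylsilyl)acetylide 4 (not isolated)
Conditions: 3, n-BuLi, THF, −78 °C; then 2, −78 → 0 °C
Reagents that add atoms: ethynyltrimethylsilane (3), C#C[Si](C)(C)C
Why: 1,2-Addition of a lithium acetylide to an aldehyde builds C3–C4; the carbinol is racemic because it is oxidised in the next step.

Step 3
Reactants: 5 rac-5-[(4-methoxybenzyl)oxy]-1-(trimethylsilyl)pent-1-yn-3-ol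
Product: 6 5-[(4-methoxybenzyl)oxy]-1-(trimethylsilyl)pent-1-yn-3-one
Conditions: Dess–Martin periodinane, NaHCO3, CH2Cl2, 0 °C → rt
Reagents that add atoms: none
Why: Dess–Martin oxidation of a secondary propargylic alcohol gives the achiral ynone without touching the PMB ether or the C–Si bond.

Step 4
Reactants: 6 5-[(4-methoxybenzyl)oxy]-1-(trimethylsilyl)pent-1-yn-3-one
Product: 7 (3S)-5-[(4-methoxybenzyl)oxy]-1-(trimethylsilyl)pent-1-yn-3-ol
Conditions: ketoreductase (KRED, NADPH-dependent alcohol dehydrogenase, (S)-selective), NADP+ (cat.), i-PrOH, phosphate buffer pH 7.0, 30 °C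
Reagents that add atoms: none
Why: Enzymatic asymmetric ketone reduction: the ketoreductase delivers hydride from NADPH to one face of the ynone and sets C3 as S, with i-PrOH recycling the cofactor.

Step 5
Reactants: 7 (3S)-5-[(4-methoxybenzyl)oxy]-1-(trimethylsilyl)pent-1-yn-3-ol
Product: 8 (3S)-3-[(tert-butyldimethylsilyl)oxy]-5-[(4-methoxybenzyl)oxy]-1-(trimethylsilyl)pent-1-yne
Conditions: TBSCl, imidazole, DMF, rt
Reagents that add atoms: tert-butyldimethylsilyl chloride, CC(C)(C)[Si](C)(C)Cl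
Why: Silyl ether formation protects the C3 carbinol for the organometallic steps; the stereocentre is not touched.

Step 6
Reactants: 8 (3S)-3-[(tert-butyldimethylsilyl)oxy]-5-[(4-methoxybenzyl)oxy]-1-(trimethylsilyl)pent-1-yne
Product: 9 (3S)-3-[(tert-butyldimethylsilyl)oxy]-5-[(4-methoxybenzyl)oxy]pent-1-yne
Conditions: K2CO3, MeOH, 0 °C → rt
Reagents that add atoms: none
Why: Methanolysis (protodesilylation) cleaves only the alkynyl C–Si bond; the O–TBS ether is stable.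

Step 7
Reactants: 9 (3S)-3-[(tert-butyldimethylsilyl)oxy]-5-[(4-methoxybenzyl)oxy]pent-1-yne
Product: 11 methyl (4S)-4-[(tert-butyldimethylsilyl)oxy]-6-[(4-methoxybenzyl)oxy]hex-2-ynoate, via lithium acetylide 10 (not isolated)
Conditions: n-BuLi, THF, −78 °C; then ClCO2Me, −78 → −20 °C
Reagents that add atoms: methyl chloroformate, COC(=O)Cl
Why: Acylation of the lithium acetylide with a chloroformate gives the ynoate; its ester carbon becomes C6.

Step 8
Reactants: 11 methyl (4S)-4-[(tert-butyldimethylsilyl)oxy]-6-[(4-methoxybenzyl)oxy]hex-2-ynoate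
Product: 13 methyl (2Z,4S)-4-[(tert-butyldimethylsilyl)oxy]-6-[(4-methoxybenzyl)oxy]-3-methylhex-2-enoate, via alkenylcuprate 12 (not isolated)
Conditions: Me2CuLi (from MeLi, CuI), THF, −78 °C; MeOH/aq. NH4Cl quench at −78 °C
Reagents that add atoms: lithium dimethylcuprate, [Li+].C[Cu-]C
Why: Syn-carbocupration of the ynoate (Gilman conjugate addition) followed by low-temperature protonation with retention gives only the Z-enoate, which fixes the Z-C4=C5 alkene and installs C15.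

Step 9
Reactants: 13 methyl (2Z,4S)-4-[(tert-butyldimethylsilyl)oxy]-6-[(4-methoxybenzyl)oxy]-3-methylhex-2-enoate
Product: 14 (2Z,4S)-4-[(tert-butyldimethylsilyl)oxy]-6-[(4-methoxybenzyl)oxy]-3-methylhex-2-en-1-ol
Conditions: i-Bu2AlH (2.5 equiv), CH2Cl2, −78 °C; aq. KNaC4H4O6 work-up
Reagents that add atoms: none
Why: 1,2-Reduction of the enoate by the aluminium hydride gives the allylic alcohol without changing the alkene geometry.

Step 10
Reactants: 14 (2Z,4S)-4-[(tert-butyldimethylsilyl)oxy]-6-[(4-methoxybenzyl)oxy]-3-methylhex-2-en-1-ol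
Product: 15 (2Z,4S)-4-[(tert-butyldimethylsilyl)oxy]-6-[(4-methoxybenzyl)oxy]-3-methylhex-2-enal
Conditions: Dess–Martin periodinane, NaHCO3, CH2Cl2, 0 °C; crude enal used at once
Reagents that add atoms: none
Why: Buffered Dess–Martin oxidation gives the Z-enal without acid or base that would isomerise it to the E-isomer.

Step 11
Reactants: 15 (2Z,4S)-4-[(tert-butyldimethylsilyl)oxy]-6-[(4-methoxybenzyl)oxy]-3-methylhex-2-enal; 16 methyl propiolate
Product: 18 methyl (4R,5Z,7S)-7-[(tert-butyldimethylsilyl)oxy]-4-hydroxy-9-[(4-methoxybenzyl)oxy]-6-methylnon-5-en-2-ynoate, via methylzinc acetylide 17 (not isolated)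
Conditions: 16, Me2Zn, (S,S)-ProPhenol (20 mol%), Ph3P=O (40 mol%), toluene, 4 °C
Reagents that add atoms: methyl propiolate (16), C#CC(=O)OC
Why: Trost dinuclear zinc–ProPhenol asymmetric alkynylation: the chiral catalyst delivers the zinc acetylide to the Si face of the enal and sets C6 as R under catalyst control.

Step 12
Reactants: 18 methyl (4R,5Z,7S)-7-[(tert-butyldimethylsilyl)oxy]-4-hydroxy-9-[(4-methoxybenzyl)oxy]-6-methylnon-5-en-2-ynoate
Product: 19 methyl (4R,5Z,7S)-7-[(tert-butyldimethylsilyl)oxy]-9-[(4-methoxybenzyl)oxy]-6-methyl-4-[(triethylsilyl)oxy]non-5-en-2-ynoate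
Conditions: TESCl, imidazole, CH2Cl2, 0 °C
Reagents that add atoms: chlorotriethylsilane, CC[Si](Cl)(CC)CC
Why: Silylation gives a labile TES ether at C6 that blocks lactonisation and proton transfer during the cuprate step and can later be removed next to TBS.

Step 13
Reactants: 20 (1-bromoethenyl)trimethylsilane; 21 oxirane
Product: 23 3-(trimethylsilyl)but-3-en-1-ol, via Grignard reagent 22 (not isolated)
Conditions: Mg, THF, reflux; then CuI (5 mol%), oxirane, −30 → 0 °C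
Reagents that add atoms: oxirane (21), C1CO1
Why: Copper-catalysed ring opening of the epoxide by the alkenyl Grignard reagent gives the C8–C10/C14 unit with the future iodoalkene masked as a vinylsilane.

Step 14
Reactants: 23 3-(trimethylsilyl)but-3-en-1-ol
Product: 24 (4-bromobut-1-en-2-yl)trimethylsilane
Conditions: CBr4, PPh3, CH2Cl2, 0 °C
Reagents that add atoms: tetrabromomethane, BrC(Br)(Br)Br
Why: Appel bromination converts the primary alcohol into the bromide needed for Grignard formation.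

Step 15
Reactants: 19 methyl (4R,5Z,7S)-7-[(tert-butyldimethylsilyl)oxy]-9-[(4-methoxybenzyl)oxy]-6-methyl-4-[(triethylsilyl)oxy]non-5-en-2-ynoate; 24 (4-bromobut-1-en-2-yl)trimethylsilane; 25 2-(iodomethyl)-4,4,5,5-tetramethyl-1,3,2-dioxaborolane
Product: 29 methyl (2Z,4R,5Z,7S)-7-[(tert-butyldimethylsilyl)oxy]-9-[(4-methoxybenzyl)oxy]-6-methyl-2-[(4,4,5,5-tetramethyl-1,3,2-dioxaborolan-2-yl)methyl]-4-[(triethylsilyl)oxy]-3-[3-(trimethylsilyl)but-3-en-1-yl]nona-2,5-dienoate, via Grignard reagent 26 (not isolated), via dialkylcuprate 27 (not isolated), via alkenylcuprate 28 (not isolated)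
Conditions: 24, Mg, THF; CuBr·SMe2 (0.5 equiv per RMgBr), −78 → −40 °C; 19, −78 °C; then HMPA, 25, −78 → 0 °C
Reagents that add atoms: (4-bromobut-1-en-2-yl)trimethylsilane (24), BrCCC(=C)[Si](C)(C)C; 2-(iodomethyl)-4,4,5,5-tetramethyl-1,3,2-dioxaborolane (25), ICB1OC(C)(C)C(C)(C)O1
Why: Syn-carbocupration of the ynoate followed by alkylation of the alkenylcopper with retention (three-component coupling) gives the tetrasubstituted enoate with the ester cis to C6 and the C13 carbon cis to the C8 chain.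

Step 16
Reactants: 29 the allylboronate of step 15
Product: 30 methyl (2Z,4R,5Z,7S)-7-[(tert-butyldimethylsilyl)oxy]-2-(hydroxymethyl)-9-[(4-methoxybenzyl)oxy]-6-methyl-4-[(triethylsilyl)oxy]-3-[3-(trimethylsilyl)but-3-en-1-yl]nona-2,5-dienoate
Conditions: NaBO3·4H2O, THF/H2O (1:1), rt
Reagents that add atoms: sodium perborate, [Na+].[O-]OB=O
Why: Oxidation of the C–B bond (1,2-boronate migration to oxygen) turns the allylboronate into the C13 allylic alcohol without allylic transposition.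

Step 17
Reactants: 30 the hydroxymethyl dienoate of step 16
Product: 32 (5R)-5-{(1Z,3S)-3-[(tert-butyldimethylsilyl)oxy]-5-[(4-methoxybenzyl)oxy]-2-methylpent-1-en-1-yl}-3-(hydroxymethyl)-4-[3-(trimethylsilyl)but-3-en-1-yl]furan-2(5H)-one, via hydroxy ester 31 (not isolated)
Conditions: PPTS (cat.), MeOH/CH2Cl2, 0 °C → rt
Reagents that add atoms: none
Why: Mild acid methanolysis removes the TES ether but not the TBS ether, and the freed C6–OH, held cis to the ester, lactonises at once to ring A with C6 unchanged.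

Step 18
Reactants: 32 the hydroxymethyl butenolide of step 17
Product: 33 (5R)-5-{(1Z,3S)-3-[(tert-butyldimethylsilyl)oxy]-5-[(4-methoxybenzyl)oxy]-2-methylpent-1-en-1-yl}-3-{[(tert-butyldimethylsilyl)oxy]methyl}-4-[3-(trimethylsilyl)but-3-en-1-yl]furan-2(5H)-one
Conditions: TBSCl, imidazole, CH2Cl2, 0 °C
Reagents that add atoms: tert-butyldimethylsilyl chloride, CC(C)(C)[Si](C)(C)Cl
Why: Silylation protects the C13 primary allylic alcohol against the later oxidations.

Step 19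
Reactants: 33 the bis-TBS vinylsilane butenolide of step 18
Product: 34 (5R)-5-{(1Z,3S)-3-[(tert-butyldimethylsilyl)oxy]-5-[(4-methoxybenzyl)oxy]-2-methylpent-1-en-1-yl}-3-{[(tert-butyldimethylsilyl)oxy]methyl}-4-(3-iodobut-3-en-1-yl)furan-2(5H)-one
Conditions: NIS, MeCN/ClCH2CN (4:1), rt, dark
Reagents that add atoms: N-iodosuccinimide, O=C1CCC(=O)N1I
Why: Ipso-iododesilylation of the vinylsilane gives the 2-iodoalkene; the C4=C5 and butenolide alkenes are electron-poor and far slower to react.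

Step 20
Reactants: 34 the iodoalkene PMB ether of step 19
Product: 35 (5R)-5-{(1Z,3S)-3-[(tert-butyldimethylsilyl)oxy]-5-hydroxy-2-methylpent-1-en-1-yl}-3-{[(tert-butyldimethylsilyl)oxy]methyl}-4-(3-iodobut-3-en-1-yl)furan-2(5H)-one
Conditions: DDQ, CH2Cl2/pH 7 buffer (10:1), 0 °C → rt
Reagents that add atoms: none
Why: Oxidative cleavage of the PMB ether frees only the C1 primary alcohol; silyl ethers, iodoalkene and butenolide are inert to DDQ.

Step 21
Reactants: 35 the C1 primary alcohol of step 20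
Product: 36 (3S,4Z)-3-[(tert-butyldimethylsilyl)oxy]-5-[(2R)-4-{[(tert-butyldimethylsilyl)oxy]methyl}-3-(3-iodobut-3-en-1-yl)-5-oxo-2,5-dihydrofuran-2-yl]-4-methylpent-4-enal
Conditions: Dess–Martin periodinane, NaHCO3, CH2Cl2, 0 °C → rt
Reagents that add atoms: none
Why: Dess–Martin oxidation gives the β-silyloxy aldehyde, which does not eliminate under these buffered conditions.

Step 22
Reactants: 36 the iodoalkene aldehyde of step 21
Product: 38 (3S,6R,4Z)-3,13-bis[(tert-butyldimethylsilyl)oxy]-1-hydroxygermacra-4,7(11),10(14)-trien-12,6-olide (both C1 epimers), via alkenylchromium species 37 (not isolated)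
Conditions: CrCl2 (15 equiv), NiCl2 (0.15 equiv), degassed DMSO, rt, 0.002 M, slow addition of 36
Reagents that add atoms: none
Why: Nozaki–Hiyama–Kishi reaction: nickel-catalysed formation of an alkenylchromium species that adds only to the aldehyde closes ring B at C1–C10, helped by the Z-alkene and the butenolide; the C1 configuration is not relied on because both epimers converge in steps 23–24.

Step 23
Reactants: 38 the macrocyclic allylic alcohol of step 22
Product: 39 (3S,6R,4Z)-3,13-bis[(tert-butyldimethylsilyl)oxy]-1-oxogermacra-4,7(11),10(14)-trien-12,6-olide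
Conditions: Dess–Martin periodinane, NaHCO3, CH2Cl2, 0 °C; used at once
Reagents that add atoms: none
Why: Dess–Martin oxidation turns both C1 epimers into the single cross-conjugated enone.

Step 24
Reactants: 39 the macrocyclic enone of step 23
Product: 40 (1R,3S,6R,4Z)-3,13-bis[(tert-butyldimethylsilyl)oxy]-1-hydroxygermacra-4,7(11),10(14)-trien-12,6-olide
Conditions: (S)-Me-CBS oxazaborolidine (1 equiv), catecholborane, toluene, −78 °C
Reagents that add atoms: none
Why: Corey–Bakshi–Shibata reduction: the 1,1-disubstituted alkenyl group (C10) is the large substituent and C2H2 the small one, so the (S)-catalyst gives the 1R allylic alcohol under catalyst control, with 1,2-selectivity and no reduction of the lactone.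

Step 25
Reactants: 40 the (1R)-alcohol of step 24
Product: 41 (1R,3S,6R,4Z)-3,13-bis[(tert-butyldimethylsilyl)oxy]-1-(chloroacetoxy)germacra-4,7(11),10(14)-trien-12,6-olide
Conditions: (ClCH2CO)2O, pyridine, CH2Cl2, 0 °C
Reagents that add atoms: chloroacetic anhydride, ClCC(=O)OC(=O)CCl
Why: Acylation masks C1–OH as a chloroacetate, an ester that can later be removed in the presence of acetates.

Step 26
Reactants: 41 the chloroacetate of step 25
Product: 42 (1R,3S,6R,4Z)-1-(chloroacetoxy)-3,13-dihydroxygermacra-4,7(11),10(14)-trien-12,6-olide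
Conditions: HF·pyridine, THF, 0 °C → rt
Reagents that add atoms: none
Why: Fluoride-mediated desilylation under mildly acidic conditions removes both TBS ethers and leaves the chloroacetate and the base-sensitive butenolide intact.

Step 27
Reactants: 42 the diol of step 26
Product: 43 (1R,3S,6R,4Z)-3,13-diacetoxy-1-(chloroacetoxy)germacra-4,7(11),10(14)-trien-12,6-olide
Conditions: Ac2O, pyridine, DMAP (cat.), CH2Cl2, 0 °C
Reagents that add atoms: acetic anhydride, CC(=O)OC(C)=O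
Why: Acetylation of the C3 and C13 hydroxyls installs both acetates of the target in one operation.

Step 28
Reactants: 43 the diacetate chloroacetate of step 27
Product: 44 (1R,3S,6R,4Z)-3,13-diacetoxy-1-hydroxygermacra-4,7(11),10(14)-trien-12,6-olide (CNP0227830.1)
Conditions: thiourea, NaHCO3, EtOH, 50 °C
Reagents that add atoms: none
Why: Selective dechloroacetylation: thiourea S-alkylates the chloroacetate and then cyclises to release the C1 alcohol, a path not open to the acetates.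

**Compound list**
1 | 3-[(4-methoxybenzyl)oxy]propan-1-ol | OCCCOCc1ccc(OC)cc1 | starting material
2 | 3-[(4-methoxybenzyl)oxy]propanal | O=CCCOCc1ccc(OC)cc1 | intermediate
3 | ethynyltrimethylsilane | C#C[Si](C)(C)C | starting material
4 | lithium (trimethylsilyl)acetylide (not isolated) | [Li]C#C[Si](C)(C)C | intermediate
5 | rac-5-[(4-methoxybenzyl)oxy]-1-(trimethylsilyl)pent-1-yn-3-ol | C[Si](C)(C)C#CC(O)CCOCc1ccc(OC)cc1 | intermediate
6 | 5-[(4-methoxybenzyl)oxy]-1-(trimethylsilyl)pent-1-yn-3-one | C[Si](C)(C)C#CC(=O)CCOCc1ccc(OC)cc1 | intermediate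
7 | (3S)-5-[(4-methoxybenzyl)oxy]-1-(trimethylsilyl)pent-1-yn-3-ol | C[Si](C)(C)C#C[C@@H](O)CCOCc1ccc(OC)cc1 | intermediate
8 | (3S)-3-[(TBS)oxy]-5-[(PMB)oxy]-1-(trimethylsilyl)pent-1-yne | C[Si](C)(C)C#C[C@@H](O[Si](C)(C)C(C)(C)C)CCOCc1ccc(OC)cc1 | intermediate
9 | (3S)-3-[(TBS)oxy]-5-[(PMB)oxy]pent-1-yne | C#C[C@@H](O[Si](C)(C)C(C)(C)C)CCOCc1ccc(OC)cc1 | intermediate
10 | lithium acetylide of 9 (not isolated) | [Li]C#C[C@@H](O[Si](C)(C)C(C)(C)C)CCOCc1ccc(OC)cc1 | intermediate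
11 | methyl (4S)-4-[(TBS)oxy]-6-[(PMB)oxy]hex-2-ynoate | COC(=O)C#C[C@@H](O[Si](C)(C)C(C)(C)C)CCOCc1ccc(OC)cc1 | intermediate
12 | lithium alkenyl(methyl)cuprate from syn-addition of Me2CuLi to 11, Cu on C2 cis to the new methyl (not isolated) | COC(=O)/C([Cu-]C)=C(/C)[C@@H](O[Si](C)(C)C(C)(C)C)CCOCc1ccc(OC)cc1.[Li+] | intermediate
13 | methyl (2Z,4S)-4-[(TBS)oxy]-6-[(PMB)oxy]-3-methylhex-2-enoate | COC(=O)/C=C(/C)[C@@H](O[Si](C)(C)C(C)(C)C)CCOCc1ccc(OC)cc1 | intermediate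
14 | (2Z,4S)-4-[(TBS)oxy]-6-[(PMB)oxy]-3-methylhex-2-en-1-ol | OC/C=C(/C)[C@@H](O[Si](C)(C)C(C)(C)C)CCOCc1ccc(OC)cc1 | intermediate
15 | (2Z,4S)-4-[(TBS)oxy]-6-[(PMB)oxy]-3-methylhex-2-enal | O=C/C=C(/C)[C@@H](O[Si](C)(C)C(C)(C)C)CCOCc1ccc(OC)cc1 | intermediate
16 | methyl propiolate | C#CC(=O)OC | starting material
17 | methylzinc acetylide of methyl propiolate (not isolated) | C[Zn]C#CC(=O)OC | intermediate
18 | methyl (4R,5Z,7S)-7-[(TBS)oxy]-4-hydroxy-9-[(PMB)oxy]-6-methylnon-5-en-2-ynoate | COC(=O)C#C[C@H](O)/C=C(/C)[C@@H](O[Si](C)(C)C(C)(C)C)CCOCc1ccc(OC)cc1 | intermediate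
19 | methyl (4R,5Z,7S)-7-[(TBS)oxy]-9-[(PMB)oxy]-6-methyl-4-[(TES)oxy]non-5-en-2-ynoate | COC(=O)C#C[C@H](O[Si](CC)(CC)CC)/C=C(/C)[C@@H](O[Si](C)(C)C(C)(C)C)CCOCc1ccc(OC)cc1 | intermediate
20 | (1-bromoethenyl)trimethylsilane | C=C(Br)[Si](C)(C)C | starting material
21 | oxirane | C1CO1 | starting material
22 | [1-(trimethylsilyl)ethenyl]magnesium bromide (not isolated) | C=C([Mg]Br)[Si](C)(C)C | intermediate
23 | 3-(trimethylsilyl)but-3-en-1-ol | OCCC(=C)[Si](C)(C)C | intermediate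
24 | (4-bromobut-1-en-2-yl)trimethylsilane | BrCCC(=C)[Si](C)(C)C | intermediate
25 | 2-(iodomethyl)-4,4,5,5-tetramethyl-1,3,2-dioxaborolane | ICB1OC(C)(C)C(C)(C)O1 | starting material
26 | [3-(trimethylsilyl)but-3-en-1-yl]magnesium bromide (not isolated) | Br[Mg]CCC(=C)[Si](C)(C)C | intermediate
27 | bromomagnesium bis[3-(trimethylsilyl)but-3-en-1-yl]cuprate (not isolated) | C=C(CC[Cu-]CCC(=C)[Si](C)(C)C)[Si](C)(C)C.[Mg+]Br | intermediate
28 | bromomagnesium alkenyl(alkyl)cuprate from syn-addition of 27 to 19, Cu on C2 cis to the new C3 chain (not isolated) | COC(=O)/C([Cu-]CCC(=C)[Si](C)(C)C)=C(/CCC(=C)[Si](C)(C)C)[C@H](O[Si](CC)(CC)CC)/C=C(/C)[C@@H](O[Si](C)(C)C(C)(C)C)CCOCc1ccc(OC)cc1.[Mg+]Br | intermediate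
29 | methyl (2Z,4R,5Z,7S)-7-[(TBS)oxy]-9-[(PMB)oxy]-6-methyl-2-[(Bpin)methyl]-4-[(TES)oxy]-3-[3-(trimethylsilyl)but-3-en-1-yl]nona-2,5-dienoate | COC(=O)/C(CB1OC(C)(C)C(C)(C)O1)=C(/CCC(=C)[Si](C)(C)C)[C@H](O[Si](CC)(CC)CC)/C=C(/C)[C@@H](O[Si](C)(C)C(C)(C)C)CCOCc1ccc(OC)cc1 | intermediate
30 | methyl (2Z,4R,5Z,7S)-7-[(TBS)oxy]-2-(hydroxymethyl)-9-[(PMB)oxy]-6-methyl-4-[(TES)oxy]-3-[3-(trimethylsilyl)but-3-en-1-yl]nona-2,5-dienoate | COC(=O)/C(CO)=C(/CCC(=C)[Si](C)(C)C)[C@H](O[Si](CC)(CC)CC)/C=C(/C)[C@@H](O[Si](C)(C)C(C)(C)C)CCOCc1ccc(OC)cc1 | intermediate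
31 | methyl (2Z,4R,5Z,7S)-7-[(TBS)oxy]-4-hydroxy-2-(hydroxymethyl)-9-[(PMB)oxy]-6-methyl-3-[3-(trimethylsilyl)but-3-en-1-yl]nona-2,5-dienoate (not isolated) | COC(=O)/C(CO)=C(/CCC(=C)[Si](C)(C)C)[C@H](O)/C=C(/C)[C@@H](O[Si](C)(C)C(C)(C)C)CCOCc1ccc(OC)cc1 | intermediate
32 | (5R)-5-{(1Z,3S)-3-[(TBS)oxy]-5-[(PMB)oxy]-2-methylpent-1-en-1-yl}-3-(hydroxymethyl)-4-[3-(trimethylsilyl)but-3-en-1-yl]furan-2(5H)-one | O=C1O[C@H](/C=C(/C)[C@@H](O[Si](C)(C)C(C)(C)C)CCOCc2ccc(OC)cc2)C(CCC(=C)[Si](C)(C)C)=C1CO | intermediate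
33 | (5R)-5-{(1Z,3S)-3-[(TBS)oxy]-5-[(PMB)oxy]-2-methylpent-1-en-1-yl}-3-{[(TBS)oxy]methyl}-4-[3-(trimethylsilyl)but-3-en-1-yl]furan-2(5H)-one | O=C1O[C@H](/C=C(/C)[C@@H](O[Si](C)(C)C(C)(C)C)CCOCc2ccc(OC)cc2)C(CCC(=C)[Si](C)(C)C)=C1CO[Si](C)(C)C(C)(C)C | intermediate
34 | (5R)-5-{(1Z,3S)-3-[(TBS)oxy]-5-[(PMB)oxy]-2-methylpent-1-en-1-yl}-3-{[(TBS)oxy]methyl}-4-(3-iodobut-3-en-1-yl)furan-2(5H)-one | O=C1O[C@H](/C=C(/C)[C@@H](O[Si](C)(C)C(C)(C)C)CCOCc2ccc(OC)cc2)C(CCC(I)=C)=C1CO[Si](C)(C)C(C)(C)C | intermediate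
35 | (5R)-5-{(1Z,3S)-3-[(TBS)oxy]-5-hydroxy-2-methylpent-1-en-1-yl}-3-{[(TBS)oxy]methyl}-4-(3-iodobut-3-en-1-yl)furan-2(5H)-one | O=C1O[C@H](/C=C(/C)[C@@H](O[Si](C)(C)C(C)(C)C)CCO)C(CCC(I)=C)=C1CO[Si](C)(C)C(C)(C)C | intermediate
36 | (3S,4Z)-3-[(TBS)oxy]-5-[(2R)-4-{[(TBS)oxy]methyl}-3-(3-iodobut-3-en-1-yl)-5-oxo-2,5-dihydrofuran-2-yl]-4-methylpent-4-enal | O=C1O[C@H](/C=C(/C)[C@@H](O[Si](C)(C)C(C)(C)C)CC=O)C(CCC(I)=C)=C1CO[Si](C)(C)C(C)(C)C | intermediate
37 | alkenylchromium dichloride from 36, C–I replaced by C–CrCl2 (not isolated) | O=C1O[C@H](/C=C(/C)[C@@H](O[Si](C)(C)C(C)(C)C)CC=O)C(CCC(=C)[Cr](Cl)Cl)=C1CO[Si](C)(C)C(C)(C)C | intermediate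
38 | (3S,6R,4Z)-3,13-bis[(TBS)oxy]-1-hydroxygermacra-4,7(11),10(14)-trien-12,6-olide, both C1 epimers | C=C1CCC2=C(CO[Si](C)(C)C(C)(C)C)C(=O)O[C@@H]2/C=C(/C)[C@@H](O[Si](C)(C)C(C)(C)C)CC1O | intermediate
39 | (3S,6R,4Z)-3,13-bis[(TBS)oxy]-1-oxogermacra-4,7(11),10(14)-trien-12,6-olide | C=C1CCC2=C(CO[Si](C)(C)C(C)(C)C)C(=O)O[C@@H]2/C=C(/C)[C@@H](O[Si](C)(C)C(C)(C)C)CC1=O | intermediate
40 | (1R,3S,6R,4Z)-3,13-bis[(TBS)oxy]-1-hydroxygermacra-4,7(11),10(14)-trien-12,6-olide | C=C1CCC2=C(CO[Si](C)(C)C(C)(C)C)C(=O)O[C@@H]2/C=C(/C)[C@@H](O[Si](C)(C)C(C)(C)C)C[C@H]1O | intermediate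
41 | (1R,3S,6R,4Z)-3,13-bis[(TBS)oxy]-1-(chloroacetoxy)germacra-4,7(11),10(14)-trien-12,6-olide | C=C1CCC2=C(CO[Si](C)(C)C(C)(C)C)C(=O)O[C@@H]2/C=C(/C)[C@@H](O[Si](C)(C)C(C)(C)C)C[C@H]1OC(=O)CCl | intermediate
42 | (1R,3S,6R,4Z)-1-(chloroacetoxy)-3,13-dihydroxygermacra-4,7(11),10(14)-trien-12,6-olide | C=C1CCC2=C(CO)C(=O)O[C@@H]2/C=C(/C)[C@@H](O)C[C@H]1OC(=O)CCl | intermediate
43 | (1R,3S,6R,4Z)-3,13-diacetoxy-1-(chloroacetoxy)germacra-4,7(11),10(14)-trien-12,6-olide | C=C1CCC2=C(COC(C)=O)C(=O)O[C@@H]2/C=C(/C)[C@@H](OC(C)=O)C[C@H]1OC(=O)CCl | intermediate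
44 | (1R,3S,6R,4Z)-3,13-diacetoxy-1-hydroxygermacra-4,7(11),10(14)-trien-12,6-olide (CNP0227830.1) | C=C1CCC2=C(COC(C)=O)C(=O)O[C@@H]2/C=C(/C)[C@@H](OC(C)=O)C[C@H]1O | target

**Step count and risks**
Total: 28 steps. Longest linear sequence: 26 steps (1 → 44 through steps 1–12 and 15–28); steps 13–14 make the side-chain bromide 24.

Most likely to fail:

Step 15 (three-component carbocupration and alkylation). The alkylation of the hindered alkenylcopper with 25 may be slow, and the geometry can be lost on warming. Fallback, setting out from 19 and returning at 32: the carbocupration is kept as far as alkenylcuprate 28, but this is quenched at −78 °C with I2 to give the methyl (2E,4R,5Z,7S)-2-iodo dienoate F1. PPTS in MeOH then removes the TES group to the hydroxy iodo ester F2 (not isolated), which lactonises to the 3-iodobutenolide F3. A Stille coupling of F3 with (tributylstannyl)methanol (Bu3SnCH2OH, Pd(PPh3)4, dioxane, 80 °C) installs the C13 hydroxymethyl group and gives 32, so that C13 arrives by cross-coupling and not by alkylation of the copper intermediate.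

Step 22 (Nozaki–Hiyama–Kishi closure of the ten-membered ring). Oligomerisation or slow closure of the strained ring are the risks. Fallback, setting out from 36 and returning at 39: Pinnick oxidation (NaClO2, NaH2PO4, 2-methylbut-2-ene, t-BuOH/H2O) gives the carboxylic acid F4. Thiophenol with EDC·HCl and DMAP gives the S-phenyl thioester F5. Me3SnSnMe3 with Pd(PPh3)4 in toluene at 80 °C converts the iodoalkene into the alkenylstannane F6. A thioester–stannane ketone synthesis of the Liebeskind–Srogl type (Pd2(dba)3, tri(2-furyl)phosphine, CuO2PPh2, THF, high dilution, rt) then closes ring B at the ketone oxidation level and gives enone 39 directly, so step 23 falls away.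

Step 24 (CBS reduction on the macrocycle). The ring conformation may override catalyst control, and the α-methylene ketone is sensitive. Fallback, setting out from 39 and returning at 41: Luche reduction (NaBH4, CeCl3·7H2O, MeOH, −78 °C) under substrate control. Any 1R product is 40 itself and goes on through step 25. The 1S epimer, the (1S,3S,6R,4Z)-alcohol F7, is inverted by Mitsunobu esterification with chloroacetic acid (PPh3, DIAD, toluene, 0 °C), which gives chloroacetate 41 directly.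

**Further compounds**
F1 | step 15 | methyl (2E,4R,5Z,7S)-7-[(TBS)oxy]-2-iodo-9-[(PMB)oxy]-6-methyl-4-[(TES)oxy]-3-[3-(trimethylsilyl)but-3-en-1-yl]nona-2,5-dienoate | COC(=O)/C(I)=C(/CCC(=C)[Si](C)(C)C)[C@H](O[Si](CC)(CC)CC)/C=C(/C)[C@@H](O[Si](C)(C)C(C)(C)C)CCOCc1ccc(OC)cc1
F2 | step 15 | methyl (2E,4R,5Z,7S)-7-[(TBS)oxy]-4-hydroxy-2-iodo-9-[(PMB)oxy]-6-methyl-3-[3-(trimethylsilyl)but-3-en-1-yl]nona-2,5-dienoate | COC(=O)/C(I)=C(/CCC(=C)[Si](C)(C)C)[C@H](O)/C=C(/C)[C@@H](O[Si](C)(C)C(C)(C)C)CCOCc1ccc(OC)cc1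
F3 | step 15 | (5R)-5-{(1Z,3S)-3-[(TBS)oxy]-5-[(PMB)oxy]-2-methylpent-1-en-1-yl}-3-iodo-4-[3-(trimethylsilyl)but-3-en-1-yl]furan-2(5H)-one | O=C1O[C@H](/C=C(/C)[C@@H](O[Si](C)(C)C(C)(C)C)CCOCc2ccc(OC)cc2)C(CCC(=C)[Si](C)(C)C)=C1I
F4 | step 22 | (3S,4Z)-3-[(TBS)oxy]-5-[(2R)-4-{[(TBS)oxy]methyl}-3-(3-iodobut-3-en-1-yl)-5-oxo-2,5-dihydrofuran-2-yl]-4-methylpent-4-enoic acid | O=C1O[C@H](/C=C(/C)[C@@H](O[Si](C)(C)C(C)(C)C)CC(=O)O)C(CCC(I)=C)=C1CO[Si](C)(C)C(C)(C)C
F5 | step 22 | S-phenyl (3S,4Z)-3-[(TBS)oxy]-5-[(2R)-4-{[(TBS)oxy]methyl}-3-(3-iodobut-3-en-1-yl)-5-oxo-2,5-dihydrofuran-2-yl]-4-methylpent-4-enethioate | O=C1O[C@H](/C=C(/C)[C@@H](O[Si](C)(C)C(C)(C)C)CC(=O)Sc2ccccc2)C(CCC(I)=C)=C1CO[Si](C)(C)C(C)(C)C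
F6 | step 22 | S-phenyl (3S,4Z)-3-[(TBS)oxy]-5-[(2R)-4-{[(TBS)oxy]methyl}-5-oxo-3-[3-(trimethylstannyl)but-3-en-1-yl]-2,5-dihydrofuran-2-yl]-4-methylpent-4-enethioate | O=C1O[C@H](/C=C(/C)[C@@H](O[Si](C)(C)C(C)(C)C)CC(=O)Sc2ccccc2)C(CCC(=C)[Sn](C)(C)C)=C1CO[Si](C)(C)C(C)(C)C
F7 | step 24 | (1S,3S,6R,4Z)-3,13-bis[(TBS)oxy]-1-hydroxygermacra-4,7(11),10(14)-trien-12,6-olide | C=C1CCC2=C(CO[Si](C)(C)C(C)(C)C)C(=O)O[C@@H]2/C=C(/C)[C@@H](O[Si](C)(C)C(C)(C)C)C[C@@H]1O
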